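Ring B of aspidin (C1'–C6') is a fully substituted phloroglucinol whose three oxygens differ: OH at C6', OH at C2', OMe at C4'. The route builds this ring by a cyclobutenone–siloxyalkyne benzannulation. 3-Methoxy-2-methylcyclobutenone supplies C3'–C6' as a vinylketene, and a triisopropylsiloxyalkyne supplies C1' and C2' together with the bridge CH2 and ring A, held as its tribenzyl ether. One thermal operation forms C6'–C1' and C2'–C3', closes ring B, and delivers the C6' hydroxyl, C2' silyl ether and C4' methyl ether already differentiated, with the bridge between the two phenolic carbons. Deprotection, twofold Friedel–Crafts butyrylation and gem-dimethylation of ring A finish the synthesis.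

Key step: step 6

Remark: ring A is numbered C1 (bridge carbon) to C6 and ring B C1' (bridge carbon) to C6'. Aspidin is treated as the ring A enol tautomer drawn in the target structure, and no compound of the route carries a stereocentre that has to be controlled.

Step 1
Reactants: 1 1-ethoxyprop-1-yne; 2 trichloroacetyl chloride
Product: 4 4,4-dichloro-3-ethoxy-2-methylcyclobut-2-en-1-one, via dichloroketene 3 (not isolated)
Conditions: Zn–Cu couple, Et2O–DME, 2 added over 2 h, 15–25 °C
Reagents that add atoms: none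
Why: Zinc reduces 2 to dichloroketene 3, which adds to the ynol ether in a regioselective ketene–alkyne [2+2] cycloaddition, the nucleophilic methyl-bearing alkyne carbon bonding to the ketene carbonyl carbon so that methyl ends up at C2 and ethoxy at C3.

Step 2
Reactants: 4 4,4-dichloro-3-ethoxy-2-methylcyclobut-2-en-1-one
Product: 5 3-ethoxy-2-methylcyclobut-2-en-1-one
Conditions: Zn dust, AcOH, TMEDA, EtOH, 0 °C → rt
Reagents that add atoms: none
Why: Zinc-mediated reductive dechlorination of the α,α-dichloroketone (zinc enolates protonated by AcOH) should remove both chlorines, the amine buffer protecting the acid-sensitive vinylogous ester.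

Step 3
Reactants: 5 3-ethoxy-2-methylcyclobut-2-en-1-one
Product: 6 3-methoxy-2-methylcyclobut-2-en-1-one
Conditions: anhydrous MeOH (solvent), camphorsulfonic acid (cat.), rt; evaporate and repeat once with fresh MeOH
Reagents that add atoms: methanol, CO
Why: Acid-catalysed transetherification of a vinylogous ester, in which methanol adds to C3 of the O-protonated enone and the mixed ketal loses ethanol, should be driven by the large excess of methanol as it is for squarate esters and enol ethers of cyclic 1,3-diones.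

Step 4
Reactants: 7 1,3,5-tris(benzyloxy)benzene; 8 ethyl diazoacetate
Product: 9 ethyl 2-[2,4,6-tris(benzyloxy)phenyl]acetate
Conditions: Rh2(OAc)4 (1 mol %), CH2Cl2, rt, 8 added by syringe pump to 7 (2 equiv, excess recovered)
Reagents that add atoms: none
Why: Formal aromatic C–H insertion of a rhodium carbenoid, in which the electrophilic carbenoid is attacked by the trialkoxyarene (far more nucleophilic than the benzyl phenyl rings) and the zwitterion rearomatises by proton transfer, while slow addition and excess 7 suppress carbene dimerisation and double insertion.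

Step 5
Reactants: 9 ethyl 2-[2,4,6-tris(benzyloxy)phenyl]acetate
Product: 12 triisopropyl[3-[2,4,6-tris(benzyloxy)phenyl]prop-1-yn-1-yloxy]silane, via lithium dibromoenolate 10 (not isolated), via lithium ynolate 11 (not isolated)
Conditions: CH2Br2, lithium 2,2,6,6-tetramethylpiperidide (LiTMP), THF, −78 °C; LiN(SiMe3)2; n-BuLi, −78 → 0 °C; iPr3SiOTf, −78 °C → rt
Reagents that add atoms: dibromomethane, BrCBr; triisopropylsilyl trifluoromethanesulfonate, CC(C)[Si](OS(=O)(=O)C(F)(F)F)(C(C)C)C(C)C
Why: Kowalski ynolate formation, in which dibromomethyllithium adds to the ester at −78 °C faster than the hindered, electron-rich arylacetate is enolised, the dibromo enolate 10 undergoes Br–Li exchange and 1,2-shift of the arylmethyl group (a Fritsch–Buttenberg–Wiechell-type carbenoid rearrangement) to ynolate 11, and the bulky silyl triflate captures 11 on oxygen.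

Step 6
Reactants: 6 3-methoxy-2-methylcyclobut-2-en-1-one; 12 triisopropyl[3-[2,4,6-tris(benzyloxy)phenyl]prop-1-yn-1-yloxy]silane
Product: 17 5-methoxy-4-methyl-2-[[2,4,6-tris(benzyloxy)phenyl]methyl]-3-(triisopropylsilyloxy)phenol, via vinylketene 13 (not isolated), via vinylcyclobutenone 14 (not isolated), via dienylketene 15 (not isolated), via cyclohexadienone 16 (not isolated)
Conditions: 12 (1.1 equiv), toluene (0.4 M), 80 → 110 °C, sealed tube, argon
Reagents that add atoms: none
Why: Heating opens 6 by 4π electrocyclic cleavage of its C1–C4 bond to vinylketene 13, whose ketene C=C adds the electron-rich alkyne of 12 in a [2+2] cycloaddition to give 14, and a second 4π opening to dienylketene 15 is followed by ring closure and enolisation of 16 to the phenol. This is the Danheiser benzannulation of cyclobutenones with trialkylsiloxyalkynes, the known route to resorcinol monosilyl ethers. Ring B is closed by a thermal disrotatory 6π electrocyclisation that joins the ketene carbon (C6') to the terminal methylene (C5'), and aromatisation makes the cascade irreversible. No stereocentre remains, because the quaternary carbon of racemic 14 becomes sp2 on ring opening. The one selectivity needed is the orientation of the [2+2] event, and the polarity of the ynol ether secures it: its nucleophilic β-carbon (C1', bearing the arylmethyl group) bonds to the electrophilic ketene carbon (C6') and its oxygenated carbon (C2') to C3', so the bridge lies between the two oxygenated carbons and para to the methoxy group. Only the isomer of 15 with ketene and methoxyvinyl groups cis can cyclise, reversible opening of 14 feeds it, and a small excess of 12 leaves no vinylketene to acylate the product phenol.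

Step 7
Reactants: 17 5-methoxy-4-methyl-2-[[2,4,6-tris(benzyloxy)phenyl]methyl]-3-(triisopropylsilyloxy)phenol
Product: 18 5-methoxy-4-methyl-2-[[2,4,6-tris(benzyloxy)phenyl]methyl]benzene-1,3-diol
Conditions: Bu4NF, AcOH, THF, 0 °C
Reagents that add atoms: none
Why: Fluoride-mediated cleavage of the aryl silyl ether, driven by the strong Si–F bond and buffered by AcOH, should free the C2' phenol while benzyl and methyl ethers stay inert.

Step 8
Reactants: 18 5-methoxy-4-methyl-2-[[2,4,6-tris(benzyloxy)phenyl]methyl]benzene-1,3-diol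
Product: 19 2-[(2,6-dihydroxy-4-methoxy-3-methylphenyl)methyl]benzene-1,3,5-triol
Conditions: H2 (1 atm), Pd/C (10 wt %), EtOAc–MeOH, rt; filtered under argon and used at once
Reagents that add atoms: none
Why: Palladium-catalysed hydrogenolysis should cleave the three benzyl aryl ethers and leave the methyl ether and the diarylmethane C–C bonds untouched.

Step 9
Reactants: 19 2-[(2,6-dihydroxy-4-methoxy-3-methylphenyl)methyl]benzene-1,3,5-triol
Product: 20 1-[3-[(3-butanoyl-2,4,6-trihydroxyphenyl)methyl]-2,4-dihydroxy-6-methoxy-5-methylphenyl]butan-1-one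
Conditions: butanoyl chloride (2.1 equiv), AlCl3 (5 equiv), CH2Cl2–PhNO2, 0 °C → rt; iced aq. HCl
Reagents that add atoms: butanoyl chloride, CCCC(Cl)=O
Why: Friedel–Crafts acylation of two phloroglucinol-type nuclei should place one butanoyl group on each ring, because the first acyl group deactivates its ring toward a second, C5' is the only free carbon of ring B, and any O-acyl intermediates converge by Fries rearrangement under AlCl3.

Step 10
Reactants: 20 1-[3-[(3-butanoyl-2,4,6-trihydroxyphenyl)methyl]-2,4-dihydroxy-6-methoxy-5-methylphenyl]butan-1-one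
Product: 21 aspidin, 2-butanoyl-4-[(3-butanoyl-2,6-dihydroxy-4-methoxy-5-methylphenyl)methyl]-3,5-dihydroxy-6,6-dimethylcyclohexa-2,4-dien-1-one
Conditions: NaOMe (3.5 equiv), MeI (2.2 equiv), MeOH, 0 °C → rt; prompt quench with 1 M HCl
Reagents that add atoms: iodomethane, CI
Why: Dearomative C-methylation of an acylphloroglucinol polyanion (the filicinic acid synthesis) should put both methyl groups on C5 of ring A, since ring A is the more acidic trihydroxy ring and the only one with a nuclear C–H, the second methyl enters at the same least hindered carbon to give the stable vinylogous-acid dienone, and the protic solvent favours C- over O-alkylation.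

Compound list
1 | 1-ethoxyprop-1-yne | CCOC#CC | starting material
2 | trichloroacetyl chloride | O=C(Cl)C(Cl)(Cl)Cl | starting material
3 | dichloroketene (not isolated) | O=C=C(Cl)Cl | intermediate
4 | 4,4-dichloro-3-ethoxy-2-methylcyclobut-2-en-1-one | CCOC1=C(C)C(=O)C1(Cl)Cl | intermediate
5 | 3-ethoxy-2-methylcyclobut-2-en-1-one | CCOC1=C(C)C(=O)C1 | intermediate
6 | 3-methoxy-2-methylcyclobut-2-en-1-one | COC1=C(C)C(=O)C1 | intermediate
7 | 1,3,5-tris(benzyloxy)benzene | c1ccc(COc2cc(OCc3ccccc3)cc(OCc3ccccc3)c2)cc1 | starting material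
8 | ethyl diazoacetate | CCOC(=O)C=[N+]=[N-] | starting material
9 | ethyl 2-[2,4,6-tris(benzyloxy)phenyl]acetate | CCOC(=O)Cc1c(OCc2ccccc2)cc(OCc2ccccc2)cc1OCc1ccccc1 | intermediate
10 | lithium 1,1-dibromo-3-[2,4,6-tris(benzyloxy)phenyl]prop-1-en-2-olate (not isolated) | [Li+].[O-]C(Cc1c(OCc2ccccc2)cc(OCc2ccccc2)cc1OCc1ccccc1)=C(Br)Br | intermediate
11 | lithium 3-[2,4,6-tris(benzyloxy)phenyl]prop-1-yn-1-olate (not isolated) | [Li+].[O-]C#CCc1c(OCc2ccccc2)cc(OCc2ccccc2)cc1OCc1ccccc1 | intermediate
12 | triisopropyl[3-[2,4,6-tris(benzyloxy)phenyl]prop-1-yn-1-yloxy]silane | CC(C)[Si](OC#CCc1c(OCc2ccccc2)cc(OCc2ccccc2)cc1OCc1ccccc1)(C(C)C)C(C)C | intermediate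
13 | 3-methoxy-2-methylbuta-1,3-dien-1-one (vinylketene, not isolated) | COC(=C)C(C)=C=O | intermediate
14 | 4-(1-methoxyethenyl)-4-methyl-3-(triisopropylsilyloxy)-2-[[2,4,6-tris(benzyloxy)phenyl]methyl]cyclobut-2-en-1-one (racemic, not isolated) | COC(=C)C1(C)C(=O)C(Cc2c(OCc3ccccc3)cc(OCc3ccccc3)cc2OCc2ccccc2)=C1O[Si](C(C)C)(C(C)C)C(C)C | intermediate
15 | 5-methoxy-4-methyl-3-(triisopropylsilyloxy)-2-[[2,4,6-tris(benzyloxy)phenyl]methyl]hexa-1,3,5-trien-1-one, ketene and methoxyvinyl groups cis on the central alkene (not isolated) | COC(=C)/C(C)=C(O[Si](C(C)C)(C(C)C)C(C)C)\C(Cc1c(OCc2ccccc2)cc(OCc2ccccc2)cc1OCc1ccccc1)=C=O | intermediate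
16 | 5-methoxy-4-methyl-3-(triisopropylsilyloxy)-2-[[2,4,6-tris(benzyloxy)phenyl]methyl]cyclohexa-2,4-dien-1-one (not isolated) | COC1=C(C)C(O[Si](C(C)C)(C(C)C)C(C)C)=C(Cc2c(OCc3ccccc3)cc(OCc3ccccc3)cc2OCc2ccccc2)C(=O)C1 | intermediate
17 | 5-methoxy-4-methyl-2-[[2,4,6-tris(benzyloxy)phenyl]methyl]-3-(triisopropylsilyloxy)phenol | COc1cc(O)c(Cc2c(OCc3ccccc3)cc(OCc3ccccc3)cc2OCc2ccccc2)c(O[Si](C(C)C)(C(C)C)C(C)C)c1C | intermediate
18 | 5-methoxy-4-methyl-2-[[2,4,6-tris(benzyloxy)phenyl]methyl]benzene-1,3-diol | COc1cc(O)c(Cc2c(OCc3ccccc3)cc(OCc3ccccc3)cc2OCc2ccccc2)c(O)c1C | intermediate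
19 | 2-[(2,6-dihydroxy-4-methoxy-3-methylphenyl)methyl]benzene-1,3,5-triol | COc1cc(O)c(Cc2c(O)cc(O)cc2O)c(O)c1C | intermediate
20 | 1-[3-[(3-butanoyl-2,4,6-trihydroxyphenyl)methyl]-2,4-dihydroxy-6-methoxy-5-methylphenyl]butan-1-one | CCCC(=O)c1c(O)cc(O)c(Cc2c(O)c(C)c(OC)c(C(=O)CCC)c2O)c1O | intermediate
21 | aspidin, 2-butanoyl-4-[(3-butanoyl-2,6-dihydroxy-4-methoxy-5-methylphenyl)methyl]-3,5-dihydroxy-6,6-dimethylcyclohexa-2,4-dien-1-one | CCCC(=O)C1=C(O)C(Cc2c(O)c(C)c(OC)c(C(=O)CCC)c2O)=C(O)C(C)(C)C1=O | target

Total step count: 10. Longest linear sequence: 8 steps (steps 1, 2, 3, 6, 7, 8, 9, 10, from 1-ethoxyprop-1-yne 1); the second branch (steps 4 and 5) joins at step 6.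

Steps most likely to fail

Step 6. The vinylogous-ester cyclobutenone may open too slowly. Thermal silyl migration in 12 (to a silylketene) or self-condensation of the vinylketene could then overtake the cycloaddition, and the product phenol could be consumed by acylation. The fallback gives up the ring construction and joins two preformed rings by Friedel–Crafts benzylation. It sets out from 7 and comes back at 18. Commercial 2,4,6-trihydroxy-3-methylbenzaldehyde (Cc1c(O)cc(O)c(C=O)c1O) would be methylated at its non-chelated 4-hydroxyl (MeI, 1 equiv, K2CO3, acetone) to 2,6-dihydroxy-4-methoxy-3-methylbenzaldehyde F1. Reduction (NaBH4, THF–MeOH, 0 °C) would give 2-(hydroxymethyl)-5-methoxy-4-methylbenzene-1,3-diol F2. Its ortho-quinone methide, formed with catalytic TsOH in CH2Cl2, should be trapped by an excess of 7 at a carbon between two benzyloxy groups to give 18.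

Step 10. Site control in the double alkylation may be lost, with methyl going to C1 of ring A, to C3' of ring B or to a phenoxide oxygen. Methoxide may also fragment the methylene bridge through a quinone methide and scramble the two halves. The fallback methylates ring A while ring B cannot ionise. It sets out from 17 and comes back at 21. Silylation of the C6' hydroxyl (iPr3SiOTf, 2,6-lutidine, CH2Cl2) would give 1-methoxy-2-methyl-3,5-bis(triisopropylsilyloxy)-4-[[2,4,6-tris(benzyloxy)phenyl]methyl]benzene F3. Hydrogenolysis (H2, Pd/C) would give 2-[[4-methoxy-3-methyl-2,6-bis(triisopropylsilyloxy)phenyl]methyl]benzene-1,3,5-triol F4. Monoacylation of ring A (butanoic anhydride, BF3·OEt2, CH2Cl2, 0 °C) would give 1-[2,4,6-trihydroxy-3-[[4-methoxy-3-methyl-2,6-bis(triisopropylsilyloxy)phenyl]methyl]phenyl]butan-1-one F5. Methylation (MeI, NaOMe, MeOH, 0 °C) would give 2-butanoyl-3,5-dihydroxy-4-[[4-methoxy-3-methyl-2,6-bis(triisopropylsilyloxy)phenyl]methyl]-6,6-dimethylcyclohexa-2,4-dien-1-one F6. Buffered desilylation (Bu4NF, AcOH) would give 2-butanoyl-4-[(2,6-dihydroxy-4-methoxy-3-methylphenyl)methyl]-3,5-dihydroxy-6,6-dimethylcyclohexa-2,4-dien-1-one F7. Friedel–Crafts butyrylation of C5', the only unsubstituted ring carbon left (butanoyl chloride, AlCl3, as in step 9), would then give 21.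

Step 9. Acid may break or exchange the aryl–CH2 bond of the electron-rich pentaol before it is acylated. A third acyl group may enter ring A, and 19 may oxidise in air before it reacts. The fallback acylates before the benzyl ethers are removed, so that 19 is never formed. It sets out from 18 and comes back at 20. Butanoyl chloride (2.2 equiv) and TiCl4 in CH2Cl2 at −30 → 0 °C should acylate the trialkoxyarene ring A once and, through the titanium phenoxide, C5' of ring B. The product would be 1-[3-[[3-butanoyl-2,4,6-tris(benzyloxy)phenyl]methyl]-2,4-dihydroxy-6-methoxy-5-methylphenyl]butan-1-one F8. Any congener that has lost a benzyl group next to the new ketone converges with it in the hydrogenolysis (H2, Pd/C, EtOAc) that gives 20.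

Further compounds
F1 | step 6 | 2,6-dihydroxy-4-methoxy-3-methylbenzaldehyde | COc1cc(O)c(C=O)c(O)c1C
F2 | step 6 | 2-(hydroxymethyl)-5-methoxy-4-methylbenzene-1,3-diol | COc1cc(O)c(CO)c(O)c1C
F3 | step 10 | 1-methoxy-2-methyl-3,5-bis(triisopropylsilyloxy)-4-[[2,4,6-tris(benzyloxy)phenyl]methyl]benzene | COc1cc(O[Si](C(C)C)(C(C)C)C(C)C)c(Cc2c(OCc3ccccc3)cc(OCc3ccccc3)cc2OCc2ccccc2)c(O[Si](C(C)C)(C(C)C)C(C)C)c1C
F4 | step 10 | 2-[[4-methoxy-3-methyl-2,6-bis(triisopropylsilyloxy)phenyl]methyl]benzene-1,3,5-triol | COc1cc(O[Si](C(C)C)(C(C)C)C(C)C)c(Cc2c(O)cc(O)cc2O)c(O[Si](C(C)C)(C(C)C)C(C)C)c1C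
F5 | step 10 | 1-[2,4,6-trihydroxy-3-[[4-methoxy-3-methyl-2,6-bis(triisopropylsilyloxy)phenyl]methyl]phenyl]butan-1-one | CCCC(=O)c1c(O)cc(O)c(Cc2c(O[Si](C(C)C)(C(C)C)C(C)C)cc(OC)c(C)c2O[Si](C(C)C)(C(C)C)C(C)C)c1O
F6 | step 10 | 2-butanoyl-3,5-dihydroxy-4-[[4-methoxy-3-methyl-2,6-bis(triisopropylsilyloxy)phenyl]methyl]-6,6-dimethylcyclohexa-2,4-dien-1-one | CCCC(=O)C1=C(O)C(Cc2c(O[Si](C(C)C)(C(C)C)C(C)C)cc(OC)c(C)c2O[Si](C(C)C)(C(C)C)C(C)C)=C(O)C(C)(C)C1=O
F7 | step 10 | 2-butanoyl-4-[(2,6-dihydroxy-4-methoxy-3-methylphenyl)methyl]-3,5-dihydroxy-6,6-dimethylcyclohexa-2,4-dien-1-one | CCCC(=O)C1=C(O)C(Cc2c(O)cc(OC)c(C)c2O)=C(O)C(C)(C)C1=O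
F8 | step 9 | 1-[3-[[3-butanoyl-2,4,6-tris(benzyloxy)phenyl]methyl]-2,4-dihydroxy-6-methoxy-5-methylphenyl]butan-1-one | CCCC(=O)c1c(OCc2ccccc2)cc(OCc2ccccc2)c(Cc2c(O)c(C)c(OC)c(C(=O)CCC)c2O)c1OCc1ccccc1
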